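**Retrosynthetic overview**
1. The (Z)-p-coumarate is attached last: the C18 alcohol is acylated with a diaryl phosphonoacetate, then a Z-selective olefination with protected 4-hydroxybenzaldehyde.
2. The myrcene-type diene comes from ene–yne metathesis of a C13 alkyne with ethylene; the 8α-OH from Markovnikov hydration of a Δ7 alkene.
3. Key disconnection: the C9–C11 bond is made by a Johnson–Claisen [3,3]-sigmatropic rearrangement of a 7β-allylic alcohol (from epoxidation and Wharton transposition of a 9-keto-Δ7 enone); this sets C9.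
4. Ring B is bought as (S)-carvone (its ring becomes C5–C10). Its single stereocentre (C7) steers C5, C10 and C4 and is then excised as the C7=C8 alkene.
5. Ring A is formed second, on ring B: anti-selective Mukaiyama–Michael addition at C5, then cis-selective intramolecular enolate alkylation at C10; C4 is made quaternary by enolate methylation.

Assumption: the SMILES is read literally, i.e. (4R,5S,8R,9R,10S) with a cis-fused 5β-H/10β-CH3 decalin ("5β-labdane") and the oxygenated C4 substituent α (C18); labdane atom numbers are used in all names and β is the face of the C10 methyl.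

**Route**

Step 1
Reactants: 1 methyl 5-bromopentanoate
Product: 2 [(5-bromo-1-methoxypent-1-en-1-yl)oxy]trimethylsilane (ketene silyl acetal, E/Z mixture)
Conditions: LiN(iPr)2, THF, −78 °C; Me3SiCl, −78 °C → rt; pentane filtration, distillation
Reagents that add atoms: chlorotrimethylsilane, C[Si](C)(C)Cl
Why: Kinetic ester enolate formation and O-silylation give the ketene silyl acetal; no stereocentre is formed and the E/Z ratio is irrelevant.

Step 2
Reactants: 3 (S)-(+)-carvone [(5S)-2-methyl-5-(prop-1-en-2-yl)cyclohex-2-en-1-one]; 2 ketene silyl acetal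
Product: 4 methyl 5-bromo-2-[(1S,5S)-2-methyl-3-oxo-5-(prop-1-en-2-yl)cyclohexyl]pentanoate (ring substituents at C1 and C5 trans; epimers at the ester α-carbon and at ring C2)
Conditions: TiCl4, CH2Cl2, −78 °C; aq. K2CO3
Reagents that add atoms: none
Why: Mukaiyama–Michael addition to the TiCl4-activated enone occurs at C5 anti to the C7 isopropenyl group (axial attack, isopropenyl equatorial), so the bought stereocentre sets C5; the C4 and C10 epimer mixtures are erased later.

Step 3
Reactants: 4 keto ester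
Product: 5 methyl 9-oxo-7β-(prop-1-en-2-yl)-11,12,13,14,15,16,17,19-octanor-5β-labdan-18-oate (cis-fused decalone: C5–H and C10–CH3 both β; both C4 epimers)
Conditions: KOtBu, THF–t-BuOH, 0 °C → rt
Reagents that add atoms: none
Why: Intramolecular C-alkylation (6-exo-tet) of the thermodynamic C10 enolate: the C5 chain is axial (trans to the equatorial isopropenyl) and delivers C1 to the same face, giving the cis-fused ring A with the C10 methyl β.

Step 4
Reactants: 5 cis-decalone ester
Product: 6 methyl 9-oxo-7β-(prop-1-en-2-yl)-11,12,13,14,15,16-hexanor-5β-labdan-18-oate (4β-CH3, 4α-CO2CH3; both C8 epimers)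
Conditions: LiN(iPr)2 (2.3 equiv), THF–DMPU, −78 → −20 °C; MeI, −78 → 0 °C
Reagents that add atoms: iodomethane, CI
Why: Double enolate methylation: the ketone enolate takes CH3 at C8 (configuration irrelevant) and the ester enolate at C4 from the β face, because in the chair locked by the equatorial isopropenyl the α trajectory is blocked by the syn-axial C9, so CH3 enters equatorially and CO2CH3 ends α.

Step 5
Reactants: 6 dimethylated keto ester
Product: 8 methyl 9-oxo-11,12,13,14,15,16-hexanor-5β-labd-7-en-18-oate, via α-methoxy hydroperoxide 7 (not isolated)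
Conditions: O3, CH2Cl2–MeOH, −78 °C; then Cu(OAc)2·H2O, FeSO4·7H2O, −20 °C → rt
Reagents that add atoms: none
Why: Criegee ozonolysis in methanol followed by ferrous/cupric-mediated alkoxy-radical β-scission (Schreiber fragmentation) excises the isopropenyl group and oxidises the C7 radical to the conjugated C7=C8 enone; the used-up C7 stereocentre disappears here.

Step 6
Reactants: 8 enone
Product: 9 methyl 7β,8β-epoxy-9-oxo-11,12,13,14,15,16-hexanor-5β-labdan-18-oate
Conditions: 30 % H2O2, NaOH (cat.), MeOH, 0 °C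
Reagents that add atoms: hydrogen peroxide, OO
Why: Weitz–Scheffer nucleophilic epoxidation: hydroperoxide adds to C7 anti to the 1,3-related C5–C4 bond (the same control as in carvone epoxidation), giving the β-epoxide.

Step 7
Reactants: 9 epoxy ketone
Product: 10 methyl 7β-hydroxy-11,12,13,14,15,16-hexanor-5β-labd-8-en-18-oate
Conditions: N2H4·H2O, AcOH (cat.), MeOH, 0 °C → rt
Reagents that add atoms: none
Why: Wharton transposition: the epoxy hydrazone loses N2 and the epoxide C7–O bond is retained, giving the 7β-allylic alcohol with a C8=C9 alkene.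

Step 8
Reactants: 10 allylic alcohol
Product: 12 12-ethyl 18-methyl 13,14,15,16-tetranor-5β-labd-7-ene-12,18-dioate, via ketene acetal 11 (not isolated)
Conditions: CH3C(OEt)3, EtCO2H (cat.), xylene, 140 °C (EtOH distilled off)
Reagents that add atoms: triethyl orthoacetate, CCOC(C)(OCC)OCC
Why: Johnson–Claisen [3,3]-sigmatropic rearrangement forms the C9–C11 bond suprafacially, on the β face from which the C7–O bond departs, setting C9 (side chain β, H α) and moving the alkene to C7=C8.

Step 9
Reactants: 12 diester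
Product: 13 13,14,15,16-tetranor-5β-labd-7-ene-12,18-diol
Conditions: LiAlH4, THF, 0 °C → reflux
Reagents that add atoms: none
Why: Hydride reduction of both esters to primary alcohols; no stereocentre is touched.

Step 10
Reactants: 13 diol
Product: 14 18-hydroxy-13,14,15,16-tetranor-5β-labd-7-en-12-yl 4-methylbenzenesulfonate
Conditions: TsCl (1.05 equiv), Et3N, DMAP (cat.), CH2Cl2, −20 → 0 °C
Reagents that add atoms: 4-methylbenzenesulfonyl chloride, Cc1ccc(cc1)S(=O)(=O)Cl
Why: Sulfonylation is selective for the unhindered C12 primary alcohol over the neopentyl C18 alcohol.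

Step 11
Reactants: 14 monotosylate
Product: 15 15,16-dinor-5β-labd-7-en-13-yn-18-ol
Conditions: LiC≡CH·H2NCH2CH2NH2 (3 equiv), DMSO, rt
Reagents that add atoms: lithium acetylide–ethylenediamine complex, [Li+].[C-]#C.NCCN
Why: SN2 alkylation of acetylide by the primary tosylate adds C13–C14; the C18 alkoxide is a bystander.

Step 12
Reactants: 15 enyne alcohol
Product: 16 15,16-dinor-5β-labd-13-yne-8α,18-diol
Conditions: Co(acac)2 (20 mol %), PhSiH3, O2 (1 atm), THF, rt
Reagents that add atoms: dioxygen, O=O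
Why: Mukaiyama hydration by hydrogen-atom transfer: H adds to C7 and the tertiary C8 radical is trapped by O2 on the α face, anti to the syn-axial C10 methyl and the C9 side chain, giving the 8α-alcohol; the alkyne is far less reactive.

Step 13
Reactants: 16 alkyne diol
Product: 17 5β-labda-13(16),14-diene-8α,18-diol
Conditions: second-generation Grubbs catalyst (5 mol %), ethylene (1 atm), toluene, 80 °C
Reagents that add atoms: ethylene, C=C
Why: Ene–yne cross-metathesis with ethylene converts the terminal alkyne into the 2-substituted buta-1,3-diene; no stereocentre is involved.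

Step 14
Reactants: 17 diene diol
Product: 18 8α-hydroxy-5β-labda-13(16),14-dien-18-yl (diphenoxyphosphoryl)acetate
Conditions: (PhO)2P(O)CH2CO2H, DCC, DMAP (cat.), CH2Cl2, 0 °C → rt
Reagents that add atoms: (diphenoxyphosphoryl)acetic acid, OC(=O)CP(=O)(Oc1ccccc1)Oc1ccccc1
Why: Steglich esterification acylates only the primary C18 alcohol; the tertiary C8 alcohol does not react.

Step 15
Reactants: 18 phosphonoacetate; 19 4-[(tert-butyldimethylsilyl)oxy]benzaldehyde
Product: 21 8α-hydroxy-5β-labda-13(16),14-dien-18-yl (2Z)-3-(4-hydroxyphenyl)prop-2-enoate (target CNP0197278.5), via aryl silyl ether 20 (not isolated)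
Conditions: NaI, DBU, THF, −78 → 0 °C; then AcOH, Bu4NF, 0 °C
Reagents that add atoms: none
Why: Ando-type Horner–Wadsworth–Emmons olefination with the diaryl phosphonate gives the (Z)-enoate under kinetic control, and buffered fluoride then cleaves the aryl silyl ether without touching the ester or the alkene geometry.

**Compound list**
1 | methyl 5-bromopentanoate | COC(=O)CCCCBr | starting material
2 | [(5-bromo-1-methoxypent-1-en-1-yl)oxy]trimethylsilane (E/Z) | COC(=CCCCBr)O[Si](C)(C)C | intermediate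
3 | (S)-(+)-carvone | CC1=CC[C@@H](CC1=O)C(C)=C | starting material
4 | methyl 5-bromo-2-[(1S,5S)-2-methyl-3-oxo-5-(prop-1-en-2-yl)cyclohexyl]pentanoate (epimers at ester α-C and ring C2) | COC(=O)C(CCCBr)[C@H]1C[C@H](C(C)=C)CC(=O)C1C | intermediate
5 | methyl 9-oxo-7β-(prop-1-en-2-yl)-11,12,13,14,15,16,17,19-octanor-5β-labdan-18-oate (C4 epimers) | C[C@]12CCCC(C(=O)OC)[C@H]1C[C@H](C(C)=C)CC2=O | intermediate
6 | methyl 9-oxo-7β-(prop-1-en-2-yl)-11,12,13,14,15,16-hexanor-5β-labdan-18-oate (C8 epimers) | C[C@]12CCC[C@@](C)(C(=O)OC)[C@H]1C[C@H](C(C)=C)C(C)C2=O | intermediate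
7 | methyl 7β-(1-hydroperoxy-1-methoxyethyl)-9-oxo-11,12,13,14,15,16-hexanor-5β-labdan-18-oate | C[C@]12CCC[C@@](C)(C(=O)OC)[C@H]1C[C@H](C(C)(OC)OO)C(C)C2=O | intermediate (not isolated)
8 | methyl 9-oxo-11,12,13,14,15,16-hexanor-5β-labd-7-en-18-oate | C[C@]12CCC[C@@](C)(C(=O)OC)[C@H]1CC=C(C)C2=O | intermediate
9 | methyl 7β,8β-epoxy-9-oxo-11,12,13,14,15,16-hexanor-5β-labdan-18-oate | C[C@]12CCC[C@@](C)(C(=O)OC)[C@H]1C[C@@H]3O[C@]3(C)C2=O | intermediate
10 | methyl 7β-hydroxy-11,12,13,14,15,16-hexanor-5β-labd-8-en-18-oate | C[C@]12CCC[C@@](C)(C(=O)OC)[C@H]1C[C@H](O)C(C)=C2 | intermediate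
11 | methyl 7β-[(1-ethoxyethenyl)oxy]-11,12,13,14,15,16-hexanor-5β-labd-8-en-18-oate | C[C@]12CCC[C@@](C)(C(=O)OC)[C@H]1C[C@H](OC(=C)OCC)C(C)=C2 | intermediate (not isolated)
12 | 12-ethyl 18-methyl 13,14,15,16-tetranor-5β-labd-7-ene-12,18-dioate | CCOC(=O)C[C@@H]1[C@@]2(C)CCC[C@@](C)(C(=O)OC)[C@H]2CC=C1C | intermediate
13 | 13,14,15,16-tetranor-5β-labd-7-ene-12,18-diol | OCC[C@@H]1[C@@]2(C)CCC[C@@](C)(CO)[C@H]2CC=C1C | intermediate
14 | 18-hydroxy-13,14,15,16-tetranor-5β-labd-7-en-12-yl 4-methylbenzenesulfonate | Cc1ccc(cc1)S(=O)(=O)OCC[C@@H]1[C@@]2(C)CCC[C@@](C)(CO)[C@H]2CC=C1C | intermediate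
15 | 15,16-dinor-5β-labd-7-en-13-yn-18-ol | C#CCC[C@@H]1[C@@]2(C)CCC[C@@](C)(CO)[C@H]2CC=C1C | intermediate
16 | 15,16-dinor-5β-labd-13-yne-8α,18-diol | C#CCC[C@@H]1[C@@]2(C)CCC[C@@](C)(CO)[C@H]2CC[C@@]1(C)O | intermediate
17 | 5β-labda-13(16),14-diene-8α,18-diol | C=CC(=C)CC[C@@H]1[C@@]2(C)CCC[C@@](C)(CO)[C@H]2CC[C@@]1(C)O | intermediate
18 | 8α-hydroxy-5β-labda-13(16),14-dien-18-yl (diphenoxyphosphoryl)acetate | C=CC(=C)CC[C@@H]1[C@@]2(C)CCC[C@@](C)(COC(=O)CP(=O)(Oc3ccccc3)Oc3ccccc3)[C@H]2CC[C@@]1(C)O | intermediate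
19 | 4-[(tert-butyldimethylsilyl)oxy]benzaldehyde | O=Cc1ccc(O[Si](C)(C)C(C)(C)C)cc1 | starting material
20 | 8α-hydroxy-5β-labda-13(16),14-dien-18-yl (2Z)-3-{4-[(tert-butyldimethylsilyl)oxy]phenyl}prop-2-enoate | C=CC(=C)CC[C@@H]1[C@@]2(C)CCC[C@@](C)(COC(=O)/C=C\c3ccc(O[Si](C)(C)C(C)(C)C)cc3)[C@H]2CC[C@@]1(C)O | intermediate (not isolated)
21 | 8α-hydroxy-5β-labda-13(16),14-dien-18-yl (2Z)-3-(4-hydroxyphenyl)prop-2-enoate, (4R,5S,8R,9R,10S) | C=CC(=C)CC[C@@H]1[C@@]2(C)CCC[C@@](C)(COC(=O)/C=C\c3ccc(O)cc3)[C@H]2CC[C@@]1(C)O | target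

**Totals**
Total steps: 15. Longest linear sequence: 15 (1 → 21; carvone 3 enters at step 2).

**Steps most likely to fail, with fallbacks**

Step 7 (Wharton on a ketone flanked by two fully substituted carbons; hydrazone formation may be too slow). The fallback drops the hydrazine chemistry and sets out from 9. NaBH4 (MeOH, 0 °C) reduces the ketone to methyl 7β,8β-epoxy-9-hydroxy-11,12,13,14,15,16-hexanor-5β-labdan-18-oate F1. 1,1′-Thiocarbonyldiimidazole (DMAP, toluene, 80 °C) converts it to the 9-O-(imidazol-1-ylthiocarbonyl) derivative F2. Bu3SnH/AIBN (toluene, 80 °C) then generates the C9 radical, which opens the epoxide to the allyloxy radical and, after hydrogen transfer, gives 10, where the route is rejoined.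

Step 8 (orthoester Claisen at the neopentyl C9 terminus; elimination to a diene may compete). The fallback makes the C9–C11 bond by a carbamate-directed cuprate displacement and sets out from 10. PhNCO (Et3N, CH2Cl2) gives methyl 7β-[(phenylcarbamoyl)oxy]-11,12,13,14,15,16-hexanor-5β-labd-8-en-18-oate F3. MeLi, CuBr·SMe2 and CH2=CHMgBr (THF, −78 → 0 °C) deliver vinyl syn to the carbamate (syn-SN2′, β face) to give methyl 13,14,15,16-tetranor-5β-labda-7,11-dien-18-oate F4. 9-BBN then H2O2/NaOH hydroborates only the vinyl group to methyl 12-hydroxy-13,14,15,16-tetranor-5β-labd-7-en-18-oate F5, and LiAlH4 reduces it to diol 13, where the route is rejoined.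

Step 12 (face selectivity at C8 on this cis-fused skeleton rests on conformational argument, not precedent; the alkyne might also be touched). The fallback replaces radical hydration by epoxidation and hydride opening and sets out from 15. VO(acac)2/t-BuOOH (CH2Cl2, rt) should be directed by the α-face C18 hydroxyl, which lies under ring B, to give 7α,8α-epoxy-15,16-dinor-5β-labd-13-yn-18-ol F6. LiAlH4 (THF, reflux) opens the epoxide at C7 to give 16, where the route is rejoined.

**Further compounds**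
F1 | step 7 | methyl 7β,8β-epoxy-9-hydroxy-11,12,13,14,15,16-hexanor-5β-labdan-18-oate (C9 epimers) | C[C@]12CCC[C@@](C)(C(=O)OC)[C@H]1C[C@@H]3O[C@]3(C)C2O
F2 | step 7 | methyl 7β,8β-epoxy-9-[(1H-imidazol-1-ylcarbonothioyl)oxy]-11,12,13,14,15,16-hexanor-5β-labdan-18-oate | C[C@]12CCC[C@@](C)(C(=O)OC)[C@H]1C[C@@H]3O[C@]3(C)C2OC(=S)n1ccnc1
F3 | step 8 | methyl 7β-[(phenylcarbamoyl)oxy]-11,12,13,14,15,16-hexanor-5β-labd-8-en-18-oate | C[C@]12CCC[C@@](C)(C(=O)OC)[C@H]1C[C@H](OC(=O)Nc3ccccc3)C(C)=C2
F4 | step 8 | methyl 13,14,15,16-tetranor-5β-labda-7,11-dien-18-oate | C=C[C@@H]1[C@@]2(C)CCC[C@@](C)(C(=O)OC)[C@H]2CC=C1C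
F5 | step 8 | methyl 12-hydroxy-13,14,15,16-tetranor-5β-labd-7-en-18-oate | OCC[C@@H]1[C@@]2(C)CCC[C@@](C)(C(=O)OC)[C@H]2CC=C1C
F6 | step 12 | 7α,8α-epoxy-15,16-dinor-5β-labd-13-yn-18-ol | C#CCC[C@@H]1[C@@]2(C)CCC[C@@](C)(CO)[C@H]2C[C@H]3O[C@@]13C
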